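Feature: ring B (C1' ether O, C2' OH, C3' H, C4' OH, C5' CO2H, C6' pentyl) is an olivetolic acid ring. Its C1' lies between C2' and C6', the two ketone carbons of the open tetraketide, so the C8–O–C1' ether can be made at an sp3 C1' and becomes a diaryl ether only when ring B aromatises.
Endgame: hydroxide opens the acetonide and the pyranone, O6 is debenzylated on the open keto acid (no C3=C4 alkene there), and acid re-closes the enol lactone.
Key disconnection C5'–C6': aldol cycloaromatisation of the 3-(isocoumarin-8-yloxy)-2,4-dioxononyl dioxinone to the acetonide-protected resorcylate.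
Precursor: cut at C2'–C3' (dioxinone dienolate + acid chloride) and at O–C1' (SN2 of the 8-hydroxyisocoumarin on an α-chloro-β-keto ester). C6' travels as a silylated carbinol and is oxidised last, because an unstabilised C1' enolate would attack the peri lactone carbonyl (Dieckmann closure to a benzofuranone) and a β-keto acid cannot be activated.
Ring order: benzene ring A is bought (methyl orsellinate), the pyranone ring is closed in step 4, ring B in step 15, and the pyranone is opened in step 16 and closed again in step 18.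

Key step: step 15

Remark: the target has no stereocentre. The transient centres C1' and C6' in 12–16, 18 and 20–23 are carried as racemic mixtures of diastereomers and both become sp2 by step 15.

Step 1
Reactants: 1 methyl orsellinate (methyl 2,4-dihydroxy-6-methylbenzoate)
Product: 2 methyl 2,4-bis(benzyloxy)-6-methylbenzoate
Conditions: BnBr (2.5 equiv), K2CO3 (3 equiv), DMF, 60 °C
Reagents that add atoms: benzyl bromide BrCc1ccccc1
Why: Williamson ether synthesis: with excess halide in warm DMF the hydrogen-bonded 2-OH is alkylated as well as the 4-OH, which removes both acidic protons ahead of the lithiation in step 3.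

Step 2
Reactants: 3 hexanoyl chloride
Product: 4 N-methoxy-N-methylhexanamide
Conditions: MeNH(OMe)·HCl, Et3N (2.2 equiv), CH2Cl2, 0 °C to rt
Reagents that add atoms: N,O-dimethylhydroxylamine hydrochloride Cl.CNOC
Why: N-acylation of an amine by an acid chloride gives the Weinreb amide, the acyl donor that stops cleanly at the ketone in step 3.

Step 3
Reactants: 2 methyl 2,4-bis(benzyloxy)-6-methylbenzoate; 4 N-methoxy-N-methylhexanamide
Product: 6 methyl 2,4-bis(benzyloxy)-6-(2-oxoheptyl)benzoate, via benzylic organolithium 5 (not isolated)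
Conditions: LiN(iPr)2 (1.15 equiv), THF, −78 °C; then 4, −78 to −40 °C; 1 M HCl
Reagents that add atoms: LiN(iPr)2 [Li]N(C(C)C)C(C)C (supplies the lithium of 5 only)
Why: Lateral lithiation of an ortho-toluate (the ester stabilises the benzylic anion and its two ortho substituents shield it from self-condensation) is followed by a Weinreb ketone synthesis, in which the chelated tetrahedral adduct persists until the acid quench, so that neither over-addition nor quenching of 5 by the acidic product can occur.

Step 4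
Reactants: 6 methyl 2,4-bis(benzyloxy)-6-(2-oxoheptyl)benzoate
Product: 7 6,8-bis(benzyloxy)-3-pentyl-1H-isochromen-1-one
Conditions: p-toluenesulfonic acid monohydrate (0.2 equiv), toluene, 100 °C, methanol distilled off
Reagents that add atoms: none
Why: Acid-catalysed enol lactonisation, a 6-exo-trig transesterification by the enol of the benzylic ketone, is pulled forward by removal of methanol and by the conjugation of the 2-pyranone, and acid is chosen over alkoxide because base could send the other enolate onto the ester in a Dieckmann closure to a naphthalenediol.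

Step 5
Reactants: 7 6,8-bis(benzyloxy)-3-pentyl-1H-isochromen-1-one
Product: 8 6-(benzyloxy)-8-hydroxy-3-pentyl-1H-isochromen-1-one
Conditions: BCl3 (1.1 equiv), CH2Cl2, −78 °C; then H2O
Reagents that add atoms: none
Why: Chelation-directed Lewis acid ether cleavage: BCl3 is held between the lactone carbonyl oxygen and the peri O8, so that at low temperature only this benzyl group leaves as benzyl chloride and the O6 benzyl ether stays.

Step 6
Reactants: 3 hexanoyl chloride; 9 Meldrum's acid (2,2-dimethyl-1,3-dioxane-4,6-dione)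
Product: 11 allyl 3-oxooctanoate, via acyl Meldrum's acid 10 (not isolated)
Conditions: pyridine, CH2Cl2, 0 °C to rt; then allyl alcohol, toluene, reflux
Reagents that add atoms: allyl alcohol C=CCO
Why: Meldrum's acid route to β-keto esters: C-acylation gives 10, which on heating loses acetone and CO2 through an acylketene that allyl alcohol traps.

Step 7
Reactants: 11 allyl 3-oxooctanoate
Product: 12 allyl 2-chloro-3-oxooctanoate (racemic)
Conditions: SO2Cl2 (1.0 equiv), CH2Cl2, 0 °C
Reagents that add atoms: sulfuryl chloride ClS(Cl)(=O)=O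
Why: Electrophilic α-chlorination of the enol of a β-keto ester, which with one equivalent of SO2Cl2 at 0 °C is far faster than addition to the isolated allyl alkene; the new centre is racemic and is erased later.

Step 8
Reactants: 8 6-(benzyloxy)-8-hydroxy-3-pentyl-1H-isochromen-1-one; 12 allyl 2-chloro-3-oxooctanoate
Product: 13 allyl 2-{[6-(benzyloxy)-1-oxo-3-pentyl-1H-isochromen-8-yl]oxy}-3-oxooctanoate (racemic)
Conditions: K2CO3 (2.5 equiv), DMF, rt to 45 °C
Reagents that add atoms: none
Why: Williamson-type SN2 displacement of the doubly activated α-chloride by the phenoxide of 8, the usual route to 2-aryloxy-3-oxo esters, forms the O–C1' bond at an sp3 carbon, and the product rests as a doubly stabilised enolate that gains nothing by adding to the neighbouring lactone carbonyl.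

Step 9
Reactants: 13 allyl 2-{[6-(benzyloxy)-1-oxo-3-pentyl-1H-isochromen-8-yl]oxy}-3-oxooctanoate
Product: 14 allyl 2-{[6-(benzyloxy)-1-oxo-3-pentyl-1H-isochromen-8-yl]oxy}-3-hydroxyoctanoate (diastereomer mixture)
Conditions: NaBH4 (0.6 equiv), THF–MeOH, −40 to −20 °C
Reagents that add atoms: none
Why: Chemoselective borohydride reduction of the ketone (allyl ester and conjugated lactone are inert at this temperature) removes the β-dicarbonyl acidity of C1'–H, so that the carboxyl group can later be freed without decarboxylation and activated; no control over the two transient centres is needed because steps 14 and 15 flatten both.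

Step 10
Reactants: 14 allyl 2-{[6-(benzyloxy)-1-oxo-3-pentyl-1H-isochromen-8-yl]oxy}-3-hydroxyoctanoate
Product: 15 allyl 2-{[6-(benzyloxy)-1-oxo-3-pentyl-1H-isochromen-8-yl]oxy}-3-[(tert-butyldimethylsilyl)oxy]octanoate
Conditions: TBSOTf, 2,6-lutidine, CH2Cl2, 0 °C
Reagents that add atoms: tert-butyldimethylsilyl triflate CC(C)(C)[Si](C)(C)OS(=O)(=O)C(F)(F)F
Why: Standard silylation of a hindered secondary alcohol by a silyl triflate and a non-nucleophilic pyridine base; the ether blocks lactonisation and acyl transfer during carboxyl activation.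

Step 11
Reactants: 15 allyl 2-{[6-(benzyloxy)-1-oxo-3-pentyl-1H-isochromen-8-yl]oxy}-3-[(tert-butyldimethylsilyl)oxy]octanoate
Product: 16 2-{[6-(benzyloxy)-1-oxo-3-pentyl-1H-isochromen-8-yl]oxy}-3-[(tert-butyldimethylsilyl)oxy]octanoic acid
Conditions: Pd(PPh3)4 (5 mol%), morpholine (1.5 equiv), THF, 0 °C to rt
Reagents that add atoms: none
Why: Tsuji–Trost deallylation: zerovalent palladium ionises the allyl ester to a π-allyl complex, which morpholine captures, under near-neutral conditions that leave lactone, silyl ether and benzyl ether untouched.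

Step 12
Reactants: 16 2-{[6-(benzyloxy)-1-oxo-3-pentyl-1H-isochromen-8-yl]oxy}-3-[(tert-butyldimethylsilyl)oxy]octanoic acid; 17 2,2,6-trimethyl-4H-1,3-dioxin-4-one
Product: 20 6-(3-{[6-(benzyloxy)-1-oxo-3-pentyl-1H-isochromen-8-yl]oxy}-4-[(tert-butyldimethylsilyl)oxy]-2-oxononyl)-2,2-dimethyl-4H-1,3-dioxin-4-one, via acid chloride 18 (not isolated), via lithium dienolate 19 (not isolated)
Conditions: 16, Me2C=C(Cl)NMe2 (1.05 equiv), CH2Cl2, 0 °C; 17 (2.6 equiv), LiN(SiMe3)2 (2.5 equiv), THF, −78 °C; 18 added to 19, −78 °C; 1 M HCl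
Reagents that add atoms: 1-chloro-N,N,2-trimethylprop-1-en-1-amine CC(C)=C(Cl)N(C)C (chlorine of 18 only); LiN(SiMe3)2 [Li]N([Si](C)(C)C)[Si](C)(C)C (lithium of 19 only)
Why: Claisen-type γ-C-acylation of the vinylogous lithium enolate of the dioxinone by an acid chloride, the standard entry to 6-(2-oxoalkyl)dioxinones: the neutral chloroenamine spares the silyl ether, the acid chloride reacts far faster than the electron-rich, peri-shielded lactone carbonyl, and the second equivalent of 19 removes the most acidic proton of the product at C3' and not at C1'.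

Step 13
Reactants: 20 6-(3-{[6-(benzyloxy)-1-oxo-3-pentyl-1H-isochromen-8-yl]oxy}-4-[(tert-butyldimethylsilyl)oxy]-2-oxononyl)-2,2-dimethyl-4H-1,3-dioxin-4-one
Product: 21 6-(3-{[6-(benzyloxy)-1-oxo-3-pentyl-1H-isochromen-8-yl]oxy}-4-hydroxy-2-oxononyl)-2,2-dimethyl-4H-1,3-dioxin-4-one
Conditions: HF·pyridine, THF–pyridine, 0 °C to rt
Reagents that add atoms: none
Why: Fluoride-driven cleavage of the Si–O bond in a weakly acidic medium, which avoids the retro-aldol and E1cB pathways that a basic fluoride source would open in the β-hydroxy ketone.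

Step 14
Reactants: 21 6-(3-{[6-(benzyloxy)-1-oxo-3-pentyl-1H-isochromen-8-yl]oxy}-4-hydroxy-2-oxononyl)-2,2-dimethyl-4H-1,3-dioxin-4-one
Product: 22 6-(3-{[6-(benzyloxy)-1-oxo-3-pentyl-1H-isochromen-8-yl]oxy}-2,4-dioxononyl)-2,2-dimethyl-4H-1,3-dioxin-4-one (C1' labile and largely enolised)
Conditions: Dess–Martin periodinane (1.1 equiv), CH2Cl2, 0 °C to rt; short silica plug, used at once
Reagents that add atoms: none
Why: Dess–Martin oxidation turns the β-hydroxy ketone into the 1,3-diketone under neutral conditions, a known way to finish diketo-dioxinones, and the reagent is kept near one equivalent so that the enolised C1' position is not oxidised further.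

Step 15
Reactants: 22 6-(3-{[6-(benzyloxy)-1-oxo-3-pentyl-1H-isochromen-8-yl]oxy}-2,4-dioxononyl)-2,2-dimethyl-4H-1,3-dioxin-4-one
Product: 24 6-{[6-(benzyloxy)-1-oxo-3-pentyl-1H-isochromen-8-yl]oxy}-7-hydroxy-2,2-dimethyl-5-pentyl-4H-1,3-benzodioxin-4-one, via aldol carbinol 23 (not isolated)
Conditions: Et3N (3 equiv), CH2Cl2, rt
Reagents that add atoms: none
Why: Et3N sets up the enolate equilibria of 22; the productive anion, formed by loss of a C3' proton, is a vinylogous ester enolate that is nucleophilic at the dioxinone α-carbon C5', and this carbon adds to the C6' ketone, which the α-aryloxy group makes more electrophilic, to give carbinol 23. E1cB loss of the C6' hydroxyl and enolisation of the C2' ketone then deliver the benzene ring irreversibly, with O4' and the carboxyl group still tied together in the acetonide. The closest known reaction type is the amine- or carbonate-mediated cycloaromatisation of 6-(2,4-dioxoalkyl)-1,3-dioxin-4-ones to acetonide-protected 6-alkyl-2,4-dihydroxybenzoates, and the oxygen substituent on the central carbon is the only extension. Ring B closes in a 6-(enolexo)-exo-trig mode and no stereocentre remains, since C1' and C6' of 23 both become sp2. The step needs C–C closure to beat closure through oxygen to a pyranone; the dioxinone ring holds C5' on the same side of the alkene as the side chain and within reach of C6', and a mild, non-nucleophilic base at room temperature opens neither the ketene nor the retro-Claisen channel. The aryloxy group stands on the carbon next to each ketone and so has no β-elimination path, and addition of the C1' enolate to the peri lactone carbonyl would give a non-enolisable 2,2-diacylbenzofuranone that can only revert, so aromatisation drains all the equilibria.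

Step 16
Reactants: 24 6-{[6-(benzyloxy)-1-oxo-3-pentyl-1H-isochromen-8-yl]oxy}-7-hydroxy-2,2-dimethyl-5-pentyl-4H-1,3-benzodioxin-4-one
Product: 25 3-[5-(benzyloxy)-2-carboxy-3-(2-oxoheptyl)phenoxy]-4,6-dihydroxy-2-pentylbenzoic acid
Conditions: KOH (5 M aq., excess), DMSO, 70 °C, argon; then 1 M HCl to pH 2–3 at 0 °C
Reagents that add atoms: potassium hydroxide [K+].[OH-]
Why: Saponification by acyl–oxygen cleavage: hydroxide opens the enol lactone to the keto carboxylate and the hindered aryl acylal to the salicylate with loss of acetone, both carboxylates resist decarboxylation in base, and a Smiles migration of ring A from O1' to O2' has no driving force because the C2' phenoxide, para to the carboxyl carbon, is the better stabilised one.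

Step 17
Reactants: 25 3-[5-(benzyloxy)-2-carboxy-3-(2-oxoheptyl)phenoxy]-4,6-dihydroxy-2-pentylbenzoic acid
Product: 26 3-[2-carboxy-5-hydroxy-3-(2-oxoheptyl)phenoxy]-4,6-dihydroxy-2-pentylbenzoic acid
Conditions: H2 (1 atm), 10% Pd/C, EtOAc–MeOH, rt
Reagents that add atoms: none
Why: Catalytic hydrogenolysis of the aryl benzyl ether is run on the open keto acid, in which the C3=C4 alkene of the isocoumarin does not exist, so that over-reduction to a dihydroisocoumarin cannot take place.

Step 18
Reactants: 26 3-[2-carboxy-5-hydroxy-3-(2-oxoheptyl)phenoxy]-4,6-dihydroxy-2-pentylbenzoic acid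
Product: 27 4,6-dihydroxy-3-[(6-hydroxy-1-oxo-3-pentyl-1H-isochromen-8-yl)oxy]-2-pentylbenzoic acid (target)
Conditions: CF3CO2H (10 vol%), CH2Cl2–MeCN, rt
Reagents that add atoms: none
Why: Acid-catalysed lactol formation between the ring A carboxyl group and the side-chain ketone (6-exo-trig) followed by dehydration gives the conjugated enol lactone, the known fate of 2-(2-oxoalkyl)benzoic acids, while without a coupling reagent neither depsidone formation at O2' nor any reaction of the ring B acid is expected at room temperature.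

Compound list
1 | methyl orsellinate | Cc1cc(O)cc(O)c1C(=O)OC | starting material
2 | methyl 2,4-bis(benzyloxy)-6-methylbenzoate | Cc1cc(OCc2ccccc2)cc(OCc2ccccc2)c1C(=O)OC | intermediate
3 | hexanoyl chloride | CCCCCC(=O)Cl | starting material
4 | N-methoxy-N-methylhexanamide | CCCCCC(=O)N(C)OC | intermediate
5 | [3,5-bis(benzyloxy)-2-(methoxycarbonyl)benzyl]lithium | [Li]Cc1cc(OCc2ccccc2)cc(OCc2ccccc2)c1C(=O)OC | intermediate
6 | methyl 2,4-bis(benzyloxy)-6-(2-oxoheptyl)benzoate | CCCCCC(=O)Cc1cc(OCc2ccccc2)cc(OCc2ccccc2)c1C(=O)OC | intermediate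
7 | 6,8-bis(benzyloxy)-3-pentyl-1H-isochromen-1-one | CCCCCc1cc2cc(OCc3ccccc3)cc(OCc3ccccc3)c2c(=O)o1 | intermediate
8 | 6-(benzyloxy)-8-hydroxy-3-pentyl-1H-isochromen-1-one | CCCCCc1cc2cc(OCc3ccccc3)cc(O)c2c(=O)o1 | intermediate
9 | Meldrum's acid | CC1(C)OC(=O)CC(=O)O1 | starting material
10 | 5-(1-hydroxyhexylidene)-2,2-dimethyl-1,3-dioxane-4,6-dione | CCCCCC(O)=C1C(=O)OC(C)(C)OC1=O | intermediate
11 | allyl 3-oxooctanoate | CCCCCC(=O)CC(=O)OCC=C | intermediate
12 | allyl 2-chloro-3-oxooctanoate (racemic) | CCCCCC(=O)C(Cl)C(=O)OCC=C | intermediate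
13 | allyl 2-{[6-(benzyloxy)-1-oxo-3-pentyl-1H-isochromen-8-yl]oxy}-3-oxooctanoate (racemic) | CCCCCC(=O)C(Oc1cc(OCc2ccccc2)cc2cc(CCCCC)oc(=O)c12)C(=O)OCC=C | intermediate
14 | allyl 2-{[6-(benzyloxy)-1-oxo-3-pentyl-1H-isochromen-8-yl]oxy}-3-hydroxyoctanoate (diastereomer mixture) | CCCCCC(O)C(Oc1cc(OCc2ccccc2)cc2cc(CCCCC)oc(=O)c12)C(=O)OCC=C | intermediate
15 | allyl 2-{[6-(benzyloxy)-1-oxo-3-pentyl-1H-isochromen-8-yl]oxy}-3-[(tert-butyldimethylsilyl)oxy]octanoate (diastereomer mixture) | CCCCCC(O[Si](C)(C)C(C)(C)C)C(Oc1cc(OCc2ccccc2)cc2cc(CCCCC)oc(=O)c12)C(=O)OCC=C | intermediate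
16 | 2-{[6-(benzyloxy)-1-oxo-3-pentyl-1H-isochromen-8-yl]oxy}-3-[(tert-butyldimethylsilyl)oxy]octanoic acid (diastereomer mixture) | CCCCCC(O[Si](C)(C)C(C)(C)C)C(Oc1cc(OCc2ccccc2)cc2cc(CCCCC)oc(=O)c12)C(=O)O | intermediate
17 | 2,2,6-trimethyl-4H-1,3-dioxin-4-one | CC1=CC(=O)OC(C)(C)O1 | starting material
18 | 2-{[6-(benzyloxy)-1-oxo-3-pentyl-1H-isochromen-8-yl]oxy}-3-[(tert-butyldimethylsilyl)oxy]octanoyl chloride | CCCCCC(O[Si](C)(C)C(C)(C)C)C(Oc1cc(OCc2ccccc2)cc2cc(CCCCC)oc(=O)c12)C(=O)Cl | intermediate
19 | lithium 2,2-dimethyl-6-methylidene-6H-1,3-dioxin-4-olate | [Li]OC1=CC(=C)OC(C)(C)O1 | intermediate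
20 | 6-(3-{[6-(benzyloxy)-1-oxo-3-pentyl-1H-isochromen-8-yl]oxy}-4-[(tert-butyldimethylsilyl)oxy]-2-oxononyl)-2,2-dimethyl-4H-1,3-dioxin-4-one (diastereomer mixture) | CCCCCC(O[Si](C)(C)C(C)(C)C)C(Oc1cc(OCc2ccccc2)cc2cc(CCCCC)oc(=O)c12)C(=O)CC1=CC(=O)OC(C)(C)O1 | intermediate
21 | 6-(3-{[6-(benzyloxy)-1-oxo-3-pentyl-1H-isochromen-8-yl]oxy}-4-hydroxy-2-oxononyl)-2,2-dimethyl-4H-1,3-dioxin-4-one (diastereomer mixture) | CCCCCC(O)C(Oc1cc(OCc2ccccc2)cc2cc(CCCCC)oc(=O)c12)C(=O)CC1=CC(=O)OC(C)(C)O1 | intermediate
22 | 6-(3-{[6-(benzyloxy)-1-oxo-3-pentyl-1H-isochromen-8-yl]oxy}-2,4-dioxononyl)-2,2-dimethyl-4H-1,3-dioxin-4-one (key-step precursor, C1' labile) | CCCCCC(=O)C(Oc1cc(OCc2ccccc2)cc2cc(CCCCC)oc(=O)c12)C(=O)CC1=CC(=O)OC(C)(C)O1 | intermediate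
23 | 6-{[6-(benzyloxy)-1-oxo-3-pentyl-1H-isochromen-8-yl]oxy}-5-hydroxy-2,2-dimethyl-5-pentyl-5,6-dihydro-4H-1,3-benzodioxine-4,7(8H)-dione (diastereomer mixture) | CCCCCC1(O)C(Oc2cc(OCc3ccccc3)cc3cc(CCCCC)oc(=O)c23)C(=O)CC2=C1C(=O)OC(C)(C)O2 | intermediate
24 | 6-{[6-(benzyloxy)-1-oxo-3-pentyl-1H-isochromen-8-yl]oxy}-7-hydroxy-2,2-dimethyl-5-pentyl-4H-1,3-benzodioxin-4-one (key-step product) | CCCCCc1cc2cc(OCc3ccccc3)cc(Oc3c(O)cc4OC(C)(C)OC(=O)c4c3CCCCC)c2c(=O)o1 | intermediate
25 | 3-[5-(benzyloxy)-2-carboxy-3-(2-oxoheptyl)phenoxy]-4,6-dihydroxy-2-pentylbenzoic acid | CCCCCC(=O)Cc1cc(OCc2ccccc2)cc(Oc2c(O)cc(O)c(C(=O)O)c2CCCCC)c1C(=O)O | intermediate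
26 | 3-[2-carboxy-5-hydroxy-3-(2-oxoheptyl)phenoxy]-4,6-dihydroxy-2-pentylbenzoic acid | CCCCCC(=O)Cc1cc(O)cc(Oc2c(O)cc(O)c(C(=O)O)c2CCCCC)c1C(=O)O | intermediate
27 | 4,6-dihydroxy-3-[(6-hydroxy-1-oxo-3-pentyl-1H-isochromen-8-yl)oxy]-2-pentylbenzoic acid | CCCCCc1cc2cc(O)cc(Oc3c(O)cc(O)c(C(=O)O)c3CCCCC)c2c(=O)o1 | target

Total step count: 18.
Longest linear sequence: 15 steps from methyl orsellinate (steps 1, 3, 4, 5 and 8 to 18).

Steps most likely to fail

Step 15. Closure through oxygen to a pyranone, acyl transfer from the lactone to the C1' enolate, or retro-Claisen cleavage of the crowded diketone may outrun the aldol closure.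
- The fallback sets out from 22 and comes back to the route at 27.
- Heating 22 with benzyl alcohol in toluene at 110 °C should expel acetone in a retro-hetero-Diels–Alder reaction. The acylketene is trapped as benzyl 6-{[6-(benzyloxy)-1-oxo-3-pentyl-1H-isochromen-8-yl]oxy}-3,5,7-trioxododecanoate F1. In F1, C5' is a free active methylene, a stronger and more flexible nucleophile than the dioxinone carbon.
- Cs2CO3 in CH2Cl2, then acetic acid, should close the same C5'–C6' bond by a Knoevenagel-type aldol condensation and enolisation. This gives benzyl 3-{[6-(benzyloxy)-1-oxo-3-pentyl-1H-isochromen-8-yl]oxy}-4,6-dihydroxy-2-pentylbenzoate F2.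
- Hydrogenolysis (H2, 10% Pd/C, EtOAc, stopped after two equivalents of hydrogen) removes both benzyl groups and gives 27 without any hydroxide step.

Step 8. Proton transfer from 12 to the phenoxide, attack at chlorine instead of carbon, and slow substitution by the hydrogen-bonded, peri-hindered O8 may stall the ether formation.
- The fallback sets out from 11 and 8 and comes back at 13.
- Regitz diazo transfer to 11 (4-acetamidobenzenesulfonyl azide, Et3N, MeCN, 0 °C) should give allyl 2-diazo-3-oxooctanoate F3.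
- Slow addition of F3 to 8 and Rh2(OAc)4 (1 mol%) in CH2Cl2 at reflux forms the O–C1' bond by carbenoid O–H insertion under neutral conditions. No enolate or phenoxide is involved.

Step 16. Attack of hydroxide on a carbonyl that is flanked by two ortho substituents and deactivated by the para phenoxide may be so slow that forcing conditions lead to loss of CO2 on work-up.
- The fallback sets out from 24 and comes back at 26.
- O-Benzylation of the C2' phenol (BnBr, K2CO3, DMF, rt) gives 7-(benzyloxy)-6-{[6-(benzyloxy)-1-oxo-3-pentyl-1H-isochromen-8-yl]oxy}-2,2-dimethyl-5-pentyl-4H-1,3-benzodioxin-4-one F4. F4 can no longer form the deactivating phenoxide or enter a Smiles migration.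
- Milder saponification (KOH, THF–H2O, 50 °C, cold acidification) should then give 4-(benzyloxy)-3-[5-(benzyloxy)-2-carboxy-3-(2-oxoheptyl)phenoxy]-6-hydroxy-2-pentylbenzoic acid F5.
- The hydrogenolysis conditions of step 17 remove both benzyl ethers to give 26.

Further compounds
F1 | step 15 | benzyl 6-{[6-(benzyloxy)-1-oxo-3-pentyl-1H-isochromen-8-yl]oxy}-3,5,7-trioxododecanoate | CCCCCC(=O)C(Oc1cc(OCc2ccccc2)cc2cc(CCCCC)oc(=O)c12)C(=O)CC(=O)CC(=O)OCc1ccccc1
F2 | step 15 | benzyl 3-{[6-(benzyloxy)-1-oxo-3-pentyl-1H-isochromen-8-yl]oxy}-4,6-dihydroxy-2-pentylbenzoate | CCCCCc1cc2cc(OCc3ccccc3)cc(Oc3c(O)cc(O)c(C(=O)OCc4ccccc4)c3CCCCC)c2c(=O)o1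
F3 | step 8 | allyl 2-diazo-3-oxooctanoate | CCCCCC(=O)C(=[N+]=[N-])C(=O)OCC=C
F4 | step 16 | 7-(benzyloxy)-6-{[6-(benzyloxy)-1-oxo-3-pentyl-1H-isochromen-8-yl]oxy}-2,2-dimethyl-5-pentyl-4H-1,3-benzodioxin-4-one | CCCCCc1cc2cc(OCc3ccccc3)cc(Oc3c(OCc5ccccc5)cc4OC(C)(C)OC(=O)c4c3CCCCC)c2c(=O)o1
F5 | step 16 | 4-(benzyloxy)-3-[5-(benzyloxy)-2-carboxy-3-(2-oxoheptyl)phenoxy]-6-hydroxy-2-pentylbenzoic acid | CCCCCC(=O)Cc1cc(OCc2ccccc2)cc(Oc2c(OCc3ccccc3)cc(O)c(C(=O)O)c2CCCCC)c1C(=O)O
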